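Read in reciprocal hours, a decay is one number, its rate constant, and for free monomer that number is the slope of the log-drop ln(charge/[free monomer]) against time.

in all of them: initiator 150 mM

|  | free monomer | transfer agent | remark | time |
|---|---|---|---|---|
| violet | 3 M | 0.16 M | run made earlier |  |
| blue | 3 M | 0.58 M | run made earlier |  |
| north-east | 3.0 M | 0.300 M |  | 8.0 h |
| north-west | 3.0 M | 0.900 M |  | 8.0 h |

| run | time / h | free monomer / % | monomer in chains / % | uncatalysed product / % |
|---|---|---|---|---|
| violet | 0.417 | 88.2 | 11.0 | 1.4 |
| violet | 1.00 | 74.6 | 24.5 | 0 |
| violet | 2.50 | 51.4 | 47.4 | 1.7 |
| violet | 6.00 | 24.4 | 73.3 | 1.2 |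
| blue | 0.667 | 82.9 | 16.0 | 0.1 |
| blue | 2.00 | 63.8 | 35.9 | 0.7 |
| blue | 4.00 | 50.8 | 48.6 | 1.7 |
| blue | 6.00 | 43.1 | 55.2 | 1.8 |

(standard deviation of a reading: 0.5 percentage points)



- which of these there is most of at the end, counted by the free monomer in it, north-east (free monomer / uncatalysed product / monomer in chains)
- which of these there is most of at the end, counted by the free monomer in it, north-west (free monomer / uncatalysed product / monomer in chains)
- how much there is at the end of the one of these that leads, in percent of the free monomer charged: north-east
- how much there is at the end of the one of these that leads, in percent of the free monomer charged: north-west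

Start with the blue run, where the log-drop is 0.449 at 2.00 h and 0.677 at 4.00 h. The second equal interval adds 0.228, less than the first, so this reads as a pseudo-first-order decay whose rate constant falls. If it falls exponentially, the ratio of the two intervals gives, for the blue run, a decay rate of 0.340 h⁻¹ and a starting constant of 0.310 h⁻¹. Assume the decay rate is proportional to [transfer agent], so that it scales from the blue run to another flask by the ratio of the charges.

Integrate that falling rate, and you see the log-drop climb with a time constant and level off at starting constant over decay rate. For north-east, with the decay rate scaled to its charge, the time constant is 5.69 h and the level is 1.76. Call this level the reach. But test it first: the violet run, unused so far, reckons to 24.1 % free monomer at 6.00 h, and reads 24.4 %.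

So north-east, with its reach above the 0.693 of a halving, reckons to 26.4 % free monomer at the end, and monomer in chains leads. North-west's reach is 0.587, below a halving, so it reckons to 56.1 % and free monomer leads.

The forecast gives monomer in chains at 72 % for north-east and free monomer at 54 % for north-west, holding that “The rate falls much faster with more transfer agent, which suggests the catalyst is being lost.” Your north-west figure stands above its value.

The flask gives monomer in chains at 72.9 % in north-east and free monomer at 52.5 % in north-west.

    free monomer + initiator → living end + monomer in chains (k = 2.00 M⁻¹ h⁻¹)
    free monomer + living end → monomer in chains + living end, rate k2*[living end]*[free monomer] (k = 1.90 M⁻¹ h⁻¹)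
    living end + transfer agent → dead chain (kL = 0.610 M⁻¹ h⁻¹)
    free monomer → uncatalysed product (k = 0.00480 h⁻¹)

Now read north-east early, at 2.0 h, which is about a third of its time constant. The curve has then covered 29.6 % of the reach 1.76, so you reckon 59.4 % free monomer. That early flask holds 60.2 % free monomer, and free monomer still leads there.

The runs stem from a simulated flask for an exercise; scatter was added.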